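**Retrosynthetic overview**

1. Ring atoms (rings A and B are identical): C1 carries the bridging CH2, C2 OH, C3 acetyl, C4 OH, C5 CH3, C6 OCH3. End game: mallotophenone ⇐ BCl3 cleavage of the two C2 isopropyl ethers ⇐ twofold C3 acetylation of bis(4-hydroxy-2-isopropoxy-6-methoxy-5-methylphenyl)methane.
2. Structural feature used: in each ring the neighbouring C5(CH3)–C6(OCH3) pair has the substitution pattern of an ynol ether (1-methoxyprop-1-yne). The remaining chain C1–C2–C3–C4, with oxygen on C2 and C4 and the bridge on C1, maps onto a 3-alkoxycyclobutenone bridged at cyclobutenone C2.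
3. Key disconnection: bonds C4–C5 and C6–C1 of ring A and of ring B (four bonds, one operation), back to 2,2'-methylenebis(3-isopropoxycyclobut-2-en-1-one) and two molecules of 1-methoxyprop-1-yne (twofold cyclobutenone–ynol ether benzannulation).
4. Precursors: the bis-cyclobutenone from ketene + ethoxyacetylene ([2+2]), hydrolysis to cyclobutane-1,3-dione, formaldehyde bridging at C2 and Mitsunobu O-isopropylation; the ynol ether from trichloroethylene, KOMe, n-BuLi and MeI.
5. Ring order: the two four-membered rings first, then benzene rings A and B together in the key step.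

Key step: step 7

Remark: mallotophenone has no stereocentre, so the route needs no stereocontrol; the only descriptors are alkene geometries of a reagent precursor and of transient ketenes.

**Route**

Step 1
Reactants: 1 ethoxyacetylene; 2 acetyl chloride
Product: 4 3-ethoxycyclobut-2-en-1-one, via ketene 3 (not isolated)
Conditions: Et3N, Et2O, 0 °C to rt, slow addition of 2
Reagents that add atoms: none
Why: Et3N dehydrochlorinates 2 to ketene 3, which is trapped in situ by the electron-rich alkyne in a regioselective ketene–alkyne [2+2] cycloaddition (ketene carbonyl carbon to the unsubstituted alkyne carbon), the established entry to 3-alkoxycyclobutenones.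

Step 2
Reactants: 4 3-ethoxycyclobut-2-en-1-one
Product: 5 cyclobutane-1,3-dione
Conditions: TFA, H2O, rt; concentration in vacuo, used at once
Reagents that add atoms: water (O)
Why: Acid hydrolysis of the vinylogous ester (addition of water at the alkoxy-bearing carbon and loss of ethanol) releases the 1,3-dione, a strong but labile vinylogous acid that is therefore not stored.

Step 3
Reactants: 5 cyclobutane-1,3-dione (2 equiv); 6 formaldehyde
Product: 8 2,2'-methylenebis(3-hydroxycyclobut-2-en-1-one), via 2-methylenecyclobutane-1,3-dione 7 (not isolated)
Conditions: 37% aq. CH2O (0.5 equiv), NaOAc (cat.), H2O, 0 °C to rt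
Reagents that add atoms: none
Why: Tandem Knoevenagel condensation–Michael addition: the enol of 5 attacks formaldehyde through C2, loss of water gives the 2-methylene dione 7, and a second enol adds to it at once, as dimedone, tetronic acid and 4-hydroxycoumarin do in giving their methylene-bis adducts; the four-membered dione has not itself been tested in this reaction, formaldehyde is kept limiting, and the product has no C2–H left to react further.

Step 4
Reactants: 8 2,2'-methylenebis(3-hydroxycyclobut-2-en-1-one)
Product: 9 2,2'-methylenebis(3-isopropoxycyclobut-2-en-1-one)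
Conditions: i-PrOH (2.5 equiv), PPh3, DIAD, THF, 0 °C to rt
Reagents that add atoms: propan-2-ol (CC(C)O)
Why: Mitsunobu O-alkylation of an acidic enol with a secondary alcohol; C2 is fully substituted and each dione ring is symmetrical, so only one enol ether can form per ring, and the cold neutral conditions spare the cyclobutenone.

Step 5
Reactants: 10 trichloroethylene
Product: 12 (E)-1,2-dichloro-1-methoxyethene, via dichloroacetylene 11 (not isolated)
Conditions: KOMe, THF, −50 °C to rt
Reagents that add atoms: potassium methoxide (C[O-].[K+])
Why: Methoxide eliminates HCl from 10 to dichloroacetylene 11 (kept in solution), and anti addition of methoxide followed by protonation gives the (E)-dichlorovinyl ether, the known elimination–addition route to dichloroenol ethers.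

Step 6
Reactants: 12 (E)-1,2-dichloro-1-methoxyethene
Product: 15 1-methoxyprop-1-yne, via chloro(methoxy)acetylene 13 (not isolated), via lithium methoxyacetylide 14 (not isolated)
Conditions: n-BuLi (2.2 equiv), Et2O, −78 to −40 °C; then MeI, HMPA, −40 °C to rt; distillation
Reagents that add atoms: iodomethane (CI)
Why: n-BuLi effects β-elimination of LiCl to the chloroalkyne 13 and then chlorine–lithium exchange to the lithium alkoxyacetylide 14, whose C-methylation gives the ynol ether (established dichlorovinyl ether route); the volatile product is carried on as a distilled, NMR-assayed solution, and as a methyl ether it cannot fragment by retro-ene on later heating.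

Step 7
Reactants: 9 2,2'-methylenebis(3-isopropoxycyclobut-2-en-1-one); 15 1-methoxyprop-1-yne
Product: 25 bis(4-hydroxy-2-isopropoxy-6-methoxy-5-methylphenyl)methane, via first vinylketene 16 (not isolated), via first vinylcyclobutenone 17 (not isolated), via first dienylketene 18 (not isolated), via first cyclohexadienone 19 (not isolated), via monophenol 20 (not isolated), via second vinylketene 21 (not isolated), via second vinylcyclobutenone 22 (not isolated), via second dienylketene 23 (not isolated), via second cyclohexadienone 24 (not isolated)
Conditions: 15 (6 equiv), toluene, sealed tube, 120–140 °C; then K2CO3, MeOH, rt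
Reagents that add atoms: none
Why: Proposed new method: Each 3-isopropoxycyclobutenone of 9 should open on heating (4π electrocyclic) to a 2-substituted (1-isopropoxyvinyl)ketene (16, later 21), which adds the ynol ether 15 in a [2+2] cycloaddition to give the 4-vinylcyclobutenones 17 and 22; these open again (4π) to the dienylketenes 18 and 23. Rings A and B are each closed by a thermal 6π electrocyclisation of the dienylketene, the ketene carbon (C4) bonding to the terminal CH2 of the isopropoxyvinyl group (C3), and the cyclohexadienones 19 and 24 tautomerise to the phenols 20 and 25; the bonds C4–C5 and C6–C1 themselves come from the [2+2] step. The closest known reaction type is the Danheiser benzannulation of alkyl-substituted cyclobutenones with alkoxyalkynes, which has not been shown twofold in one molecule, on a 3-alkoxycyclobutenone, or with a methylene bridge at cyclobutenone C2. No stereocentre is created in the product: the quaternary carbon of 17 and 22 forms racemic and becomes aromatic C1. The selectivity needed is the orientation of the ketene–alkyne addition, and it is secured by the polarisation of 15, whose nucleophilic methyl-bearing carbon attacks the electrophilic ketene carbonyl carbon, so that the methoxy-bearing carbon bonds to the bridge-bearing carbon and OCH3 ends up at C6 next to the bridge. Capture of the ketenes by the alkyne instead of by a phenol already formed is favoured by the excess of 15 and by the para relation of the new hydroxyl to the bridge, which keeps it away from the second ketene; the medium stays neutral, so the electron-rich diarylmethane is not exposed to acid, and the final methanolysis returns any O-acylated phenol.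

Step 8
Reactants: 25 bis(4-hydroxy-2-isopropoxy-6-methoxy-5-methylphenyl)methane
Product: 26 bis(3-acetyl-4-hydroxy-2-isopropoxy-6-methoxy-5-methylphenyl)methane
Conditions: Ac2O (2.4 equiv), BF3·OEt2, CH2Cl2, 0 °C to rt; then H2O
Reagents that add atoms: acetic anhydride (CC(=O)OC(C)=O)
Why: Friedel–Crafts acetylation (BF3-promoted, with Fries-type delivery from the phenol oxygen possible) at C3, the only unsubstituted ring carbon, which is activated by the ortho hydroxyl, the ortho isopropoxy and the para methoxy group; the mild Lewis acid and low temperature are chosen to spare the acid-sensitive diarylmethane.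

Step 9
Reactants: 26 bis(3-acetyl-4-hydroxy-2-isopropoxy-6-methoxy-5-methylphenyl)methane
Product: 27 mallotophenone, bis(3-acetyl-2,4-dihydroxy-6-methoxy-5-methylphenyl)methane
Conditions: BCl3, CH2Cl2, −78 to 0 °C; then H2O
Reagents that add atoms: none
Why: Selective Lewis acid dealkylation: BCl3 cleaves the isopropyl aryl ethers, here also assisted by chelation to the ortho acetyl carbonyl, much faster than the unchelated methyl ethers para to the ketones, so both methoxy groups and the now deactivated diarylmethane should survive.

**Compound list**

1 | ethoxyacetylene | CCOC#C | starting material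
2 | acetyl chloride | CC(=O)Cl | starting material
3 | ketene (not isolated) | C=C=O | intermediate
4 | 3-ethoxycyclobut-2-en-1-one | CCOC1=CC(=O)C1 | intermediate
5 | cyclobutane-1,3-dione | O=C1CC(=O)C1 | intermediate
6 | formaldehyde | C=O | starting material
7 | 2-methylenecyclobutane-1,3-dione (not isolated) | C=C1C(=O)CC1=O | intermediate
8 | 2,2'-methylenebis(3-hydroxycyclobut-2-en-1-one), bis-enol form of the methylene-bridged bis-dione | O=C1CC(O)=C1CC1=C(O)CC1=O | intermediate
9 | 2,2'-methylenebis(3-isopropoxycyclobut-2-en-1-one) | CC(C)OC1=C(CC2=C(OC(C)C)CC2=O)C(=O)C1 | intermediate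
10 | trichloroethylene | ClC=C(Cl)Cl | starting material
11 | dichloroacetylene (not isolated) | ClC#CCl | intermediate
12 | (E)-1,2-dichloro-1-methoxyethene | Cl/C=C(/Cl)OC | intermediate
13 | chloro(methoxy)acetylene (not isolated) | COC#CCl | intermediate
14 | lithium methoxyacetylide (not isolated) | COC#C[Li] | intermediate
15 | 1-methoxyprop-1-yne | CC#COC | intermediate
16 | 2-[(2-isopropoxy-4-oxocyclobut-1-en-1-yl)methyl]-3-isopropoxybuta-1,3-dien-1-one (first vinylketene, not isolated) | C=C(OC(C)C)C(=C=O)CC1=C(OC(C)C)CC1=O | intermediate
17 | 4-(1-isopropoxyvinyl)-4-[(2-isopropoxy-4-oxocyclobut-1-en-1-yl)methyl]-3-methoxy-2-methylcyclobut-2-en-1-one, racemic (first vinylcyclobutenone, not isolated) | COC1=C(C)C(=O)C1(CC1=C(OC(C)C)CC1=O)C(=C)OC(C)C | intermediate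
18 | (3E)-4-[(2-isopropoxy-4-oxocyclobut-1-en-1-yl)methyl]-5-isopropoxy-3-methoxy-2-methylhexa-1,3,5-trien-1-one (first dienylketene, not isolated) | O=C=C(C)/C(OC)=C(\C(=C)OC(C)C)CC1=C(OC(C)C)CC1=O | intermediate
19 | 4-[(2-isopropoxy-4-oxocyclobut-1-en-1-yl)methyl]-5-isopropoxy-3-methoxy-2-methylcyclohexa-2,4-dien-1-one (first cyclohexadienone, not isolated) | O=C1CC(OC(C)C)=C(CC2=C(OC(C)C)CC2=O)C(OC)=C1C | intermediate
20 | 2-(4-hydroxy-2-isopropoxy-6-methoxy-5-methylbenzyl)-3-isopropoxycyclobut-2-en-1-one (monophenol, not isolated) | COc1c(C)c(O)cc(OC(C)C)c1CC1=C(OC(C)C)CC1=O | intermediate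
21 | 2-(4-hydroxy-2-isopropoxy-6-methoxy-5-methylbenzyl)-3-isopropoxybuta-1,3-dien-1-one (second vinylketene, not isolated) | C=C(OC(C)C)C(=C=O)Cc1c(OC(C)C)cc(O)c(C)c1OC | intermediate
22 | 4-(4-hydroxy-2-isopropoxy-6-methoxy-5-methylbenzyl)-4-(1-isopropoxyvinyl)-3-methoxy-2-methylcyclobut-2-en-1-one, racemic (second vinylcyclobutenone, not isolated) | COC1=C(C)C(=O)C1(Cc1c(OC(C)C)cc(O)c(C)c1OC)C(=C)OC(C)C | intermediate
23 | (3E)-4-(4-hydroxy-2-isopropoxy-6-methoxy-5-methylbenzyl)-5-isopropoxy-3-methoxy-2-methylhexa-1,3,5-trien-1-one (second dienylketene, not isolated) | O=C=C(C)/C(OC)=C(\C(=C)OC(C)C)Cc1c(OC(C)C)cc(O)c(C)c1OC | intermediate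
24 | 4-(4-hydroxy-2-isopropoxy-6-methoxy-5-methylbenzyl)-5-isopropoxy-3-methoxy-2-methylcyclohexa-2,4-dien-1-one (second cyclohexadienone, not isolated) | O=C1CC(OC(C)C)=C(Cc2c(OC(C)C)cc(O)c(C)c2OC)C(OC)=C1C | intermediate
25 | bis(4-hydroxy-2-isopropoxy-6-methoxy-5-methylphenyl)methane | COc1c(C)c(O)cc(OC(C)C)c1Cc1c(OC(C)C)cc(O)c(C)c1OC | intermediate
26 | bis(3-acetyl-4-hydroxy-2-isopropoxy-6-methoxy-5-methylphenyl)methane | COc1c(C)c(O)c(C(C)=O)c(OC(C)C)c1Cc1c(OC(C)C)c(C(C)=O)c(O)c(C)c1OC | intermediate
27 | mallotophenone, bis(3-acetyl-2,4-dihydroxy-6-methoxy-5-methylphenyl)methane | COc1c(C)c(O)c(C(C)=O)c(O)c1Cc1c(O)c(C(C)=O)c(O)c(C)c1OC | target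

**Step count and risks**

Total step count: 9. Longest linear sequence: 7 steps (steps 1, 2, 3, 4, 7, 8, 9); steps 5 and 6 form the second branch and join at step 7.

Steps most likely to fail:

1. Step 7 (Proposed new method). The push–pull stabilisation of the alkoxy enone may slow ring opening so much that, at the temperature required, the vinylketenes are consumed by self-condensation or by O-acylation of the first-formed phenol faster than the alkyne captures them, or the sequence may stall after one ring. The fallback uses known chemistry and gives up the cycloaddition for the classical acylphloroglucinol assembly; it sets out from acetyl chloride 2 and comes back to the route at mallotophenone 27. Friedel–Crafts acetylation of commercial 2-methylphloroglucinol with 2 (AlCl3, PhNO2) should give 2,4,6-trihydroxy-3-methylacetophenone F1 (both open positions are equivalent). Selective methylation of the one hydroxyl that is para to the ketone and not hydrogen-bonded (Me2SO4, 1 equiv, K2CO3, acetone) should give 2,6-dihydroxy-4-methoxy-3-methylacetophenone F2. Condensation of two molecules of F2 with formaldehyde 6 at the single free ring carbon (aq. CH2O, aq. KOH, rt) then gives 27.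

2. Step 3. Hydrolytic ring opening of the strained dione, or polymerisation of the methylene dione before the second enol adds, may outrun the bridging. The fallback separates the two C–C bond formations by a Mannich sequence; it sets out from 5 and comes back at 8. Compound 5 is treated with dimethylmethyleneammonium iodide (MeCN, 0 °C) to give the isolable Mannich base 2-[(dimethylamino)methyl]-3-hydroxycyclobut-2-en-1-one F3. Warming F3 with a second equivalent of 5 (EtOH, 50 °C) expels dimethylamine and lets the second enol add to the methylene dione as it is released in low concentration, giving 8.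

3. Step 8. Attack of the electrophile or of a proton at the bridge-bearing carbon C1 may cleave or scramble the electron-rich diarylmethane before the rings are deactivated, or acylation may stop at oxygen. The fallback moves the C-acylation to neutral, photochemical conditions; it sets out from 25 and comes back at 26. O-Acetylation (Ac2O, pyridine, DMAP, rt) gives bis(4-acetoxy-2-isopropoxy-6-methoxy-5-methylphenyl)methane F4. Photo-Fries rearrangement (254 nm, degassed MeCN) should then shift each acetyl group to C3, the only open ortho position (the para position is blocked by the bridge), giving 26.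

Further compounds
F1 | step 7 | 2,4,6-trihydroxy-3-methylacetophenone | CC(=O)c1c(O)cc(O)c(C)c1O
F2 | step 7 | 2,6-dihydroxy-4-methoxy-3-methylacetophenone | CC(=O)c1c(O)cc(OC)c(C)c1O
F3 | step 3 | 2-[(dimethylamino)methyl]-3-hydroxycyclobut-2-en-1-one | CN(C)CC1=C(O)CC1=O
F4 | step 8 | bis(4-acetoxy-2-isopropoxy-6-methoxy-5-methylphenyl)methane | COc1c(C)c(OC(C)=O)cc(OC(C)C)c1Cc1c(OC(C)C)cc(OC(C)=O)c(C)c1OC
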